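**Retrosynthetic overview**
1. Target ⇐ its penta-O-benzyl ether by one global hydrogenolysis; all four stereocentres are in place before the heterocycle exists.
2. 4-Pyranone (closed last, key step): O1–C2 cyclodehydration of a 1,3,5-tricarbonyl chain on the keto form of the already tetra-oxygenated ring A. This is the non-aromatic counterpart of the C6–C5–C6 diarylpentanoid-to-chromone closure presumed in agarwood. Chain ⇐ dianion of a 2-acetylcyclohexanone + dihydrocinnamoyl Weinreb amide (C2–C3 bond); 2-acetyl ketone ⇐ ketone + acetyl donor (C4–C4a bond).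
3. Ring A (closed first): (2S,3R,4S,5S)-tris(benzyloxy)hydroxycyclohexanone ⇐ Ferrier carbocyclization of a D-glucose 5-enopyranoside. Target C6, C7, C8 are glucose C2, C3, C4; target C5 is set in that aldol closure.
4. Side chain ⇐ 3-(benzyloxy)-4-methoxybenzaldehyde by Horner–Wadsworth–Emmons olefination and C=C hydrogenation; ring B is bought.
5. Order of ring formation: carbocycle A (step 3), then the pyranone (step 8).

Assumption: the target is taken exactly as drawn, (5S,6S,7R,8S) (5-OH/6-OH cis, 6-OH/7-OH trans, 7-OH/8-OH trans), and the presumed biosynthesis as dihydrocinnamoyl diketide + C6 acyl unit → C6–C5–C6 1,3-diketone → O-cyclization/dehydration to the chromone.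

**Route**

Step 1
Reactants: 1 methyl α-D-glucopyranoside
Product: 2 methyl 6-deoxy-6-iodo-α-D-glucopyranoside
Conditions: PPh3, N-iodosuccinimide, DMF, 50 °C
Reagents that add atoms: N-iodosuccinimide, O=C1CCC(=O)N1I
Why: Hanessian (Appel-type) halogenation, in which the oxyphosphonium salt forms fastest at the only primary hydroxyl and is displaced by iodide (SN2); no stereocentre is involved.

Step 2
Reactants: 2 methyl 6-deoxy-6-iodo-α-D-glucopyranoside
Product: 3 methyl 2,3,4-tri-O-benzyl-6-deoxy-α-D-xylo-hex-5-enopyranoside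
Conditions: NaH (6 equiv), BnBr (4 equiv), DMF, 0 °C → rt
Reagents that add atoms: benzyl bromide, BrCc1ccccc1
Why: Williamson benzylation of the three secondary hydroxyls and, in the same flask, E2 loss of HI across C5–C6 give the exocyclic enol ether, with C1–C4 unchanged from D-glucose.

Step 3
Reactants: 3 methyl 2,3,4-tri-O-benzyl-6-deoxy-α-D-xylo-hex-5-enopyranoside
Product: 4 (2S,3R,4S,5S)-2,3,4-tris(benzyloxy)-5-hydroxycyclohexan-1-one
Conditions: Hg(OCOCF3)2 (10 mol %), acetone–H2O (2:1), rt
Reagents that add atoms: water, O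
Why: Ferrier carbocyclization (oxymercuration of the enol ether, loss of methanol, then 6-enolexo aldol of the mercurio-enolate onto the unmasked C1 aldehyde) closes ring A through a chair transition state with the aldehyde oxygen axial, so the new carbinol (target C5) forms mainly with OH axial and cis to the neighbouring benzyloxy group (typically ≥4:1, minor epimer removed by chromatography), while glucose C4, C3, C2 become ring C2, C3, C4 unchanged.

Step 4
Reactants: 4 (2S,3R,4S,5S)-2,3,4-tris(benzyloxy)-5-hydroxycyclohexan-1-one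
Product: 5 (2S,3R,4S,5S)-2,3,4,5-tetrakis(benzyloxy)cyclohexan-1-one
Conditions: BnOC(=NH)CCl3 (1.5 equiv), CF3SO3H (5 mol %), CH2Cl2–cyclohexane, 0 °C
Reagents that add atoms: benzyl 2,2,2-trichloroacetimidate, ClC(Cl)(Cl)C(=N)OCc1ccccc1
Why: Acid-catalysed trichloroacetimidate benzylation caps the β-hydroxyl without base, so neither retro-aldol nor β-elimination can start and C5 keeps its configuration.

Step 5
Reactants: 5 (2S,3R,4S,5S)-2,3,4,5-tetrakis(benzyloxy)cyclohexan-1-one
Product: 6 1-[(3S,4R,5S,6S)-3,4,5,6-tetrakis(benzyloxy)-2-hydroxycyclohex-1-en-1-yl]ethan-1-one (enol form of the 2-acetylcyclohexanone)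
Conditions: LiN(SiMe3)2 (2.2 equiv), THF, −78 °C; 1-acetyl-1H-benzotriazole (1.1 equiv), −78 °C; cold dilute aq. HCl
Reagents that add atoms: 1-acetyl-1H-benzotriazole, CC(=O)n1nnc2ccccc12
Why: Crossed-Claisen C-acylation of the kinetic lithium enolate (deprotonation at the unhindered CH2, not at the benzyloxy-bearing methine) with an N-acylbenzotriazole, run at −78 °C so the β-benzyloxy group is not expelled; the acylated carbon is enolized and therefore no stereocentre, and the four ring centres are untouched.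

Step 6
Reactants: 7 3-(benzyloxy)-4-methoxybenzaldehyde; 8 diethyl {2-[methoxy(methyl)amino]-2-oxoethyl}phosphonate
Product: 9 (E)-3-[3-(benzyloxy)-4-methoxyphenyl]-N-methoxy-N-methylprop-2-enamide
Conditions: NaH, THF, 0 °C → rt
Reagents that add atoms: none
Why: Horner–Wadsworth–Emmons olefination with a stabilized phosphonate gives the (E)-cinnamoyl Weinreb amide; no stereocentre is formed.

Step 7
Reactants: 9 (E)-3-[3-(benzyloxy)-4-methoxyphenyl]-N-methoxy-N-methylprop-2-enamide
Product: 10 3-[3-(benzyloxy)-4-methoxyphenyl]-N-methoxy-N-methylpropanamide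
Conditions: H2 (1 atm), Pd/C (5 %), Ph2S (1 mol %), EtOAc, rt
Reagents that add atoms: none
Why: Catalytic hydrogenation of the conjugated C=C on sulfide-moderated Pd/C, which leaves the aryl benzyl ether and the N–O bond intact and delivers the dihydrocinnamoyl unit that serves as starter in the plant.

Step 8
Reactants: 6 1-[(3S,4R,5S,6S)-3,4,5,6-tetrakis(benzyloxy)-2-hydroxycyclohex-1-en-1-yl]ethan-1-one; 10 3-[3-(benzyloxy)-4-methoxyphenyl]-N-methoxy-N-methylpropanamide
Product: 12 (5S,6S,7R,8S)-5,6,7,8-tetrakis(benzyloxy)-2-{2-[3-(benzyloxy)-4-methoxyphenyl]ethyl}-5,6,7,8-tetrahydro-4H-chromen-4-one, via triketone 11 (not isolated)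
Conditions: LiN(iPr)2 (2.3 equiv), THF, −78 → −40 °C; 10, −78 → −20 °C; cold dilute aq. HCl; crude 11, CF3CO2H, CH2Cl2, 0 °C → rt
Reagents that add atoms: none
Why: Harris-type β-diketone dianion acylation (Claisen condensation of the terminal carbanion with the Weinreb amide) builds the 1,3,5-tricarbonyl counterpart of the plant's C6–C5–C6 diarylpentanoid, and acid then drives the same O-cyclization/dehydration presumed to close the chromone (the ring enol is held cis to the chain), giving the 4-pyranone; no stereocentre is made or broken, and C5/C8 are shielded from ionization because the pyranone carbonyl is protonated first.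

Step 9
Reactants: 12 (5S,6S,7R,8S)-5,6,7,8-tetrakis(benzyloxy)-2-{2-[3-(benzyloxy)-4-methoxyphenyl]ethyl}-5,6,7,8-tetrahydro-4H-chromen-4-one
Product: 13 (5S,6S,7R,8S)-5,6,7,8-tetrahydroxy-2-[2-(3-hydroxy-4-methoxyphenyl)ethyl]-5,6,7,8-tetrahydro-4H-chromen-4-one (CNP0224308.1)
Conditions: H2 (1 atm), Pd(OH)2/C, EtOAc–MeOH (1:1), rt
Reagents that add atoms: none
Why: Hydrogenolysis cleaves the four alkyl benzyl ethers and the aryl benzyl ether, while the electron-poor, fully substituted pyranone double bonds are not reduced at 1 atm; the stereocentres are untouched.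

**Compound list**

1 | methyl α-D-glucopyranoside | CO[C@H]1O[C@H](CO)[C@@H](O)[C@H](O)[C@H]1O | starting material
2 | methyl 6-deoxy-6-iodo-α-D-glucopyranoside | CO[C@H]1O[C@H](C[I])[C@@H](O)[C@H](O)[C@H]1O | intermediate
3 | methyl 2,3,4-tri-O-benzyl-6-deoxy-α-D-xylo-hex-5-enopyranoside | CO[C@H]1OC(=C)[C@@H](OCc2ccccc2)[C@H](OCc2ccccc2)[C@H]1OCc1ccccc1 | intermediate
4 | (2S,3R,4S,5S)-2,3,4-tris(benzyloxy)-5-hydroxycyclohexan-1-one | O=C1[C@@H](OCc2ccccc2)[C@H](OCc2ccccc2)[C@@H](OCc2ccccc2)[C@@H](O)C1 | intermediate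
5 | (2S,3R,4S,5S)-2,3,4,5-tetrakis(benzyloxy)cyclohexan-1-one | O=C1[C@@H](OCc2ccccc2)[C@H](OCc2ccccc2)[C@@H](OCc2ccccc2)[C@@H](OCc2ccccc2)C1 | intermediate
6 | 1-[(3S,4R,5S,6S)-3,4,5,6-tetrakis(benzyloxy)-2-hydroxycyclohex-1-en-1-yl]ethan-1-one | CC(=O)C1=C(O)[C@@H](OCc2ccccc2)[C@H](OCc2ccccc2)[C@@H](OCc2ccccc2)[C@H]1OCc1ccccc1 | intermediate
7 | 3-(benzyloxy)-4-methoxybenzaldehyde | COc1ccc(C=O)cc1OCc1ccccc1 | starting material
8 | diethyl {2-[methoxy(methyl)amino]-2-oxoethyl}phosphonate | CCOP(=O)(OCC)CC(=O)N(C)OC | starting material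
9 | (E)-3-[3-(benzyloxy)-4-methoxyphenyl]-N-methoxy-N-methylprop-2-enamide | COc1ccc(/C=C/C(=O)N(C)OC)cc1OCc1ccccc1 | intermediate
10 | 3-[3-(benzyloxy)-4-methoxyphenyl]-N-methoxy-N-methylpropanamide | COc1ccc(CCC(=O)N(C)OC)cc1OCc1ccccc1 | intermediate
11 | 1-[(3S,4R,5S,6S)-3,4,5,6-tetrakis(benzyloxy)-2-hydroxycyclohex-1-en-1-yl]-5-[3-(benzyloxy)-4-methoxyphenyl]pentane-1,3-dione (ring-enol tautomer of the triketone) | COc1ccc(CCC(=O)CC(=O)C2=C(O)[C@@H](OCc3ccccc3)[C@H](OCc3ccccc3)[C@@H](OCc3ccccc3)[C@H]2OCc2ccccc2)cc1OCc1ccccc1 | intermediate (not isolated)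
12 | (5S,6S,7R,8S)-5,6,7,8-tetrakis(benzyloxy)-2-{2-[3-(benzyloxy)-4-methoxyphenyl]ethyl}-5,6,7,8-tetrahydro-4H-chromen-4-one | COc1ccc(CCc2cc(=O)c3c(o2)[C@@H](OCc4ccccc4)[C@H](OCc4ccccc4)[C@@H](OCc4ccccc4)[C@H]3OCc4ccccc4)cc1OCc1ccccc1 | intermediate
13 | (5S,6S,7R,8S)-5,6,7,8-tetrahydroxy-2-[2-(3-hydroxy-4-methoxyphenyl)ethyl]-5,6,7,8-tetrahydro-4H-chromen-4-one | COc1ccc(CCc2cc(=O)c3c(o2)[C@@H](O)[C@H](O)[C@@H](O)[C@H]3O)cc1O | target

**Step count and risks**

Total steps: 9. Longest linear sequence: 7 (steps 1–5, 8, 9).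

Most likely to fail, first: step 8. The dianion of 6 must be warmed to attack the amide, and a benzyloxy group β to the ring enolate (axial at C5 of the final skeleton) may be expelled; the acid closure must also not ionize C5–O. Fallback: set out from 6 and 10. Reduce 10 with (i-Bu)2AlH (THF, −78 °C) to 3-[3-(benzyloxy)-4-methoxyphenyl]propanal F1. Add it at −78 °C to the dilithio dianion of 6; this aldol addition is complete without warming and gives 1-[(3S,4R,5S,6S)-3,4,5,6-tetrakis(benzyloxy)-2-hydroxycyclohex-1-en-1-yl]-5-[3-(benzyloxy)-4-methoxyphenyl]-3-hydroxypentan-1-one F2. Oxidize this with Dess–Martin periodinane (NaHCO3, CH2Cl2) to the triketone 11, where the route is rejoined for the acid closure to 12.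

Second: step 5. Deprotonation may occur on the benzyloxy-bearing side, or the lithium enolate may lose the axial β-benzyloxy group. Fallback: set out from 5. Form the boron enolate on the CH2 side with (c-C6H11)2BCl/Et3N (Et2O, −78 °C); boron enolates do not expel β-alkoxy groups. Add acetaldehyde to give the aldol (2S,3R,4S,5S)-2,3,4,5-tetrakis(benzyloxy)-6-(1-hydroxyethyl)cyclohexan-1-one F3, whose two new centres are erased in the next operation. Oxidize it with Dess–Martin periodinane to 6, where the route is rejoined.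

Third: step 9. Fivefold hydrogenolysis may also cleave the allylic C5–O or C8–O bond or partly reduce the pyranone. Fallback: set out from 12 and remove the benzyl groups without hydrogen, by Lewis-acid cleavage with BCl3 and pentamethylbenzene as benzyl-cation trap (CH2Cl2, −78 °C, then MeOH). This gives 13 directly, so the route is rejoined at 13 and no new compound arises (F0).

**Further compounds**

F1 | step 8 | 3-[3-(benzyloxy)-4-methoxyphenyl]propanal | O=CCCc1ccc(OC)c(OCc2ccccc2)c1
F2 | step 8 | 1-[(3S,4R,5S,6S)-3,4,5,6-tetrakis(benzyloxy)-2-hydroxycyclohex-1-en-1-yl]-5-[3-(benzyloxy)-4-methoxyphenyl]-3-hydroxypentan-1-one (both C3 epimers) | COc1ccc(CCC(O)CC(=O)C2=C(O)[C@@H](OCc3ccccc3)[C@H](OCc3ccccc3)[C@@H](OCc3ccccc3)[C@H]2OCc2ccccc2)cc1OCc1ccccc1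
F3 | step 5 | (2S,3R,4S,5S)-2,3,4,5-tetrakis(benzyloxy)-6-(1-hydroxyethyl)cyclohexan-1-one (mixture at C6 and the carbinol carbon) | CC(O)C1C(=O)[C@@H](OCc2ccccc2)[C@H](OCc2ccccc2)[C@@H](OCc2ccccc2)[C@H]1OCc1ccccc1
F0 | step 9 | none | none
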